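The nine-membered carbocycle (C1 acetoxy carbon, C3=C4 methyl-bearing E-olefin, C6=C7 enal olefin, C9 side-chain carbon) is made by contracting an eleven-membered β-keto lactone. The step exploits the C5–C6 ring bond, whose C5 is allylic to C3=C4 and whose C6 is α to the C7 carbonyl: in the lactone these carbons are joined through a C(=O)–O bridge, zerovalent palladium ionises the allylic ester, CO2 leaves, and the C6 enolate closes on C5. One operation excises the bridge, forms the carbocycle and leaves the C7 ketone for the enal. The lactone is built from (S)-citronellal by nitro-Michael addition, vinylogous aldol addition and acylketene lactonisation.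

Key step: step 10

Remark (labels): C1–C9 are the ring carbons as defined above, C8a is the formyl carbon on C8, C10 is the side-chain methine; the same labels are used for all intermediates. TBS = tert-butyldimethylsilyl, TES = triethylsilyl, Tf = trifluoromethanesulfonyl.

Assumption: in step 4 the (S)-tryptophan-derived oxazaborolidinone is taken to direct addition to the Re face of aldehyde 9, the sense this promoter class shows with simple aliphatic aldehydes, and the intrinsic facial bias of 9 is taken to be small.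

Step 1
Reactants: 1 (tert-butyldimethylsilyloxy)acetaldehyde; 2 nitromethane
Product: 5 (E)-tert-butyldimethyl[(3-nitroprop-2-en-1-yl)oxy]silane, via nitro alcohol 3 (not isolated), via nitro mesylate 4 (not isolated)
Conditions: MeNO2 (excess), Et3N (cat.), 0 °C to rt; evaporate; then MsCl, Et3N, CH2Cl2, −20 to 0 °C
Reagents that add atoms: none
Why: Henry addition followed by E1cB elimination of the mesylate should give the conjugated nitroalkene as the more stable (E) isomer; no stereocenter survives.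

Step 2
Reactants: 6 3-methylbut-2-enal
Product: 7 tert-butyldimethyl{[(1E)-3-methylbuta-1,3-dien-1-yl]oxy}silane
Conditions: TBSOTf, Et3N, Et2O, 0 °C to rt
Reagents that add atoms: tert-butyldimethylsilyl trifluoromethanesulfonate, CC(C)(C)[Si](C)(C)OS(=O)(=O)C(F)(F)F
Why: Soft enolisation of the s-trans enal (O-silylation, then γ-deprotonation by the amine) should give the 1-silyloxy diene with an (E) enol ether.

Step 3
Reactants: 8 (S)-citronellal [(3S)-3,7-dimethyloct-6-enal]; 5 (E)-tert-butyldimethyl[(3-nitroprop-2-en-1-yl)oxy]silane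
Product: 9 (2R,3R)-3-{[(TBS)oxy]methyl}-2-[(2S)-6-methylhept-5-en-2-yl]-4-nitrobutanal
Conditions: (S)-2-[diphenyl(trimethylsilyloxy)methyl]pyrrolidine (10 mol%), 4-nitrophenol (10 mol%), 8 (1.5 equiv), toluene, 0 °C to rt
Reagents that add atoms: none
Why: Enamine-catalysed Michael addition of an aldehyde to a nitroalkene (diarylprolinol silyl ether catalysis): the diphenyl(silyloxy)methyl group blocks one face of the (E)-enamine and the synclinal open transition state gives the syn adduct, so C9 (R) and C8 (R) are set by the catalyst while C10 comes unchanged from 8.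

Step 4
Reactants: 9 (2R,3R)-nitro aldehyde; 7 silyl dienol ether
Product: 10 (2E,5R,6R,7R)-7-{[(TBS)oxy]methyl}-5-hydroxy-3-methyl-6-[(2S)-6-methylhept-5-en-2-yl]-8-nitrooct-2-enal
Conditions: 2-phenyl-1,3,2-oxazaborolidin-5-one made from N-tosyl-(S)-tryptophan and PhBCl2 (1.1 equiv), i-PrOH (1.1 equiv), EtCN, −78 °C
Reagents that add atoms: none
Why: Vinylogous Mukaiyama aldol addition at the γ-carbon (C2) of the dienol ether through an open transition state should give the (E)-C3=C4 enal from the s-trans diene, and the C1 carbinol (R) is set by reagent control, the boron-bound aldehyde being attacked on its Re face.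

Step 5
Reactants: 10 hydroxy enal
Product: 11 (2E,5R,6R,7R)-7-{[(TBS)oxy]methyl}-3-methyl-6-[(2S)-6-methylhept-5-en-2-yl]-8-nitro-1-oxooct-2-en-5-yl acetate
Conditions: Ac2O, pyridine, DMAP (cat.), CH2Cl2, 0 °C
Reagents that add atoms: acetic anhydride, CC(=O)OC(C)=O
Why: DMAP-catalysed acetylation of the secondary alcohol installs the acetate of the target; pyridine is too weak a base to affect the nitro group or the enal, and no stereocenter changes.

Step 6
Reactants: 11 acetoxy enal
Product: 12 (2E,5R,6R,7R)-7-{[(TBS)oxy]methyl}-1-hydroxy-3-methyl-6-[(2S)-6-methylhept-5-en-2-yl]-8-nitrooct-2-en-5-yl acetate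
Conditions: NaBH4, CeCl3·7H2O, MeOH, −40 °C
Reagents that add atoms: none
Why: Luche 1,2-reduction of the enal should give the primary (E)-allylic alcohol at C5 and leave acetate, nitro group and silyl ether intact.

Step 7
Reactants: 12 nitro allylic alcohol
Product: 14 (2E,5R,6R,7S)-7-{[(TBS)oxy]methyl}-1-hydroxy-3-methyl-6-[(2S)-6-methylhept-5-en-2-yl]-8-oxooct-2-en-5-yl acetate, via sodium nitronate 13 (not isolated)
Conditions: NaOMe (1.0 equiv), MeOH, 0 °C; then aq. TiCl3, NH4OAc (pH ca. 5), THF, 0 °C to rt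
Reagents that add atoms: water, O
Why: Reductive Nef reaction: trivalent titanium reduces the nitronate to the imine, which hydrolyses in the buffered medium to the C7 aldehyde; C8 keeps its configuration (only its descriptor changes) because only C7 becomes trigonal and the buffer avoids enolisation.

Step 8
Reactants: 14 hydroxy aldehyde; 15 tert-butyl diazoacetate
Product: 16 tert-butyl (4S,5R,6R,8E)-6-acetoxy-4-{[(TBS)oxy]methyl}-10-hydroxy-8-methyl-5-[(2S)-6-methylhept-5-en-2-yl]-3-oxodec-8-enoate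
Conditions: SnCl2 (10 mol%), CH2Cl2, rt
Reagents that add atoms: none
Why: Roskamp homologation: Lewis-acid-promoted addition of the diazoacetate to the aldehyde and 1,2-hydride shift with loss of N2 should give the β-keto ester, introducing C6 and the carboxyl carbon without touching the free alcohol or C8.

Step 9
Reactants: 16 hydroxy β-keto ester
Product: 18 (5S,6R,7R,9E)-5-{[(TBS)oxy]methyl}-9-methyl-6-[(2S)-6-methylhept-5-en-2-yl]-2,4-dioxo-1-oxacycloundec-9-en-7-yl acetate, via acylketene 17 (not isolated)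
Conditions: toluene, 110 °C, slow addition to 1 mM, t-BuOH distilled off
Reagents that add atoms: none
Why: Acylketene lactonisation: thermal loss of tert-butanol from the tert-butyl β-keto ester gives an acylketene that the primary allylic alcohol should trap intramolecularly, closing the eleven-membered lactone under neutral conditions.

Step 10
Reactants: 18 eleven-membered β-keto lactone
Product: 19 (1R,3E,8S,9R)-8-{[(TBS)oxy]methyl}-3-methyl-9-[(2S)-6-methylhept-5-en-2-yl]-7-oxocyclonon-3-en-1-yl acetate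
Conditions: Pd(PPh3)4 (10 mol%), THF, 2 mM, 25 to 45 °C
Reagents that add atoms: none
Why: Zerovalent palladium ionises the allylic C5–O bond of 18 to a π-allyl palladium cation (C3–C4–C5) paired with the β-keto carboxylate, which loses CO2 to give the ketone enolate regiospecifically at C6, and C–C bond formation between C6 and the unsubstituted allyl terminus C5 releases the catalyst. The closest known reaction type is the Tsuji–Saegusa decarboxylative allylation of allyl β-keto esters (the palladium-catalysed Carroll variant), which joins prenyl-type π-allyls at the primary terminus with retention of olefin geometry. The nine-membered carbocycle is closed by intramolecular enolate C-allylation, a formal 1,3-shift of C5 from oxygen to C6 that contracts the eleven-membered lactone by its C(=O)–O unit. No stereocenter is created; C1, C8, C9 and C10 are spectators, and the (E)-C3=C4 geometry should be kept because both positions at C3 are substituted and syn–anti exchange would need a σ-bond at this tertiary terminus. The step needs attack at C5 rather than C3 (nine- versus seven-membered ring) and C- rather than O-allylation: C3 is fully substituted, C6 is generated next to C5 when CO2 departs, and any O-allyl enol ether re-ionises under the same catalyst. Regiospecific enolate generation also keeps C8 and its β-silyloxy group out of the reaction.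

Step 11
Reactants: 19 nine-membered ketone
Product: 21 (1R,3E,6E,8S,9R)-8-{[(TBS)oxy]methyl}-3-methyl-9-[(2S)-6-methylhept-5-en-2-yl]-7-{[(trifluoromethyl)sulfonyl]oxy}cyclonona-3,6-dien-1-yl acetate, via potassium enolate 20 (not isolated)
Conditions: KN(SiMe3)2 (1.05 equiv), THF, −78 °C; then N-(5-chloropyridin-2-yl)triflimide, −78 °C
Reagents that add atoms: N-(5-chloropyridin-2-yl)-1,1,1-trifluoro-N-[(trifluoromethyl)sulfonyl]methanesulfonamide, FC(F)(F)S(=O)(=O)N(c1ccc(Cl)cn1)S(=O)(=O)C(F)(F)F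
Why: Kinetic deprotonation at the unhindered C6 methylene rather than the branched C8, then O-triflation, should give the C6=C7 enol triflate; beside the (E)-C3=C4 olefin only the ring-cis enolate geometry is accessible.

Step 12
Reactants: 21 enol triflate
Product: 22 (1R,3E,6E,8R,9R)-8-{[(TBS)oxy]methyl}-7-formyl-3-methyl-9-[(2S)-6-methylhept-5-en-2-yl]cyclonona-3,6-dien-1-yl acetate
Conditions: Pd(PPh3)4 (5 mol%), CO (1 atm), Bu3SnH (slow addition), LiCl, THF, 50 °C
Reagents that add atoms: carbon monoxide, [C-]#[O+]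
Why: Palladium-catalysed reductive carbonylation of a vinyl triflate (Stille-type formylation): oxidative addition, CO insertion and hydride transfer from tin should give the enal with retention of the olefin geometry.

Step 13
Reactants: 22 silyl-protected enal
Product: 23 (1R,3E,6E,8R,9R)-7-formyl-8-(hydroxymethyl)-3-methyl-9-[(2S)-6-methylhept-5-en-2-yl]cyclonona-3,6-dien-1-yl acetate
Conditions: HF·pyridine, pyridine, THF, 0 °C to rt
Reagents that add atoms: none
Why: Fluoride-mediated cleavage of the primary silyl ether; acetate and enal are stable to buffered HF and no stereocenter is involved.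

Step 14
Reactants: 23 hydroxy enal
Product: 24 (1R,3E,6E,8R,9R)-7,8-diformyl-3-methyl-9-[(2S)-6-methylhept-5-en-2-yl]cyclonona-3,6-dien-1-yl acetate (target)
Conditions: Dess–Martin periodinane, NaHCO3, CH2Cl2, 0 °C
Reagents that add atoms: none
Why: Dess–Martin oxidation of the primary alcohol under buffered, non-enolising conditions should give the C8 aldehyde without epimerisation at C8 or migration of the C6=C7 double bond.

Compound list
1 | (tert-butyldimethylsilyloxy)acetaldehyde | O=CCO[Si](C)(C)C(C)(C)C | starting material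
2 | nitromethane | C[N+](=O)[O-] | starting material
3 | 1-[(TBS)oxy]-3-nitropropan-2-ol (racemic) | OC(CO[Si](C)(C)C(C)(C)C)C[N+](=O)[O-] | intermediate
4 | 1-[(TBS)oxy]-3-nitropropan-2-yl methanesulfonate (racemic) | CS(=O)(=O)OC(CO[Si](C)(C)C(C)(C)C)C[N+](=O)[O-] | intermediate
5 | (E)-tert-butyldimethyl[(3-nitroprop-2-en-1-yl)oxy]silane | [O-][N+](=O)/C=C/CO[Si](C)(C)C(C)(C)C | intermediate
6 | 3-methylbut-2-enal | CC(C)=CC=O | starting material
7 | tert-butyldimethyl{[(1E)-3-methylbuta-1,3-dien-1-yl]oxy}silane | C=C(C)/C=C/O[Si](C)(C)C(C)(C)C | intermediate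
8 | (S)-citronellal, (3S)-3,7-dimethyloct-6-enal | O=CC[C@@H](C)CCC=C(C)C | starting material
9 | (2R,3R)-3-{[(TBS)oxy]methyl}-2-[(2S)-6-methylhept-5-en-2-yl]-4-nitrobutanal | [O-][N+](=O)C[C@H](CO[Si](C)(C)C(C)(C)C)[C@H](C=O)[C@@H](C)CCC=C(C)C | intermediate
10 | (2E,5R,6R,7R)-7-{[(TBS)oxy]methyl}-5-hydroxy-3-methyl-6-[(2S)-6-methylhept-5-en-2-yl]-8-nitrooct-2-enal | O[C@@H]([C@@H]([C@@H](CO[Si](C)(C)C(C)(C)C)C[N+](=O)[O-])[C@@H](C)CCC=C(C)C)C/C(C)=C/C=O | intermediate
11 | (2E,5R,6R,7R)-7-{[(TBS)oxy]methyl}-3-methyl-6-[(2S)-6-methylhept-5-en-2-yl]-8-nitro-1-oxooct-2-en-5-yl acetate | CC(=O)O[C@@H]([C@@H]([C@@H](CO[Si](C)(C)C(C)(C)C)C[N+](=O)[O-])[C@@H](C)CCC=C(C)C)C/C(C)=C/C=O | intermediate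
12 | (2E,5R,6R,7R)-7-{[(TBS)oxy]methyl}-1-hydroxy-3-methyl-6-[(2S)-6-methylhept-5-en-2-yl]-8-nitrooct-2-en-5-yl acetate | CC(=O)O[C@@H]([C@@H]([C@@H](CO[Si](C)(C)C(C)(C)C)C[N+](=O)[O-])[C@@H](C)CCC=C(C)C)C/C(C)=C/CO | intermediate
13 | sodium nitronate of 12 (C7 nitronate, other groups as in 12) | CC(=O)O[C@@H]([C@@H]([C@@H](CO[Si](C)(C)C(C)(C)C)C=[N+]([O-])[O-])[C@@H](C)CCC=C(C)C)C/C(C)=C/CO.[Na+] | intermediate
14 | (2E,5R,6R,7S)-7-{[(TBS)oxy]methyl}-1-hydroxy-3-methyl-6-[(2S)-6-methylhept-5-en-2-yl]-8-oxooct-2-en-5-yl acetate | CC(=O)O[C@@H]([C@@H]([C@@H](CO[Si](C)(C)C(C)(C)C)C=O)[C@@H](C)CCC=C(C)C)C/C(C)=C/CO | intermediate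
15 | tert-butyl diazoacetate | [N-]=[N+]=CC(=O)OC(C)(C)C | starting material
16 | tert-butyl (4S,5R,6R,8E)-6-acetoxy-4-{[(TBS)oxy]methyl}-10-hydroxy-8-methyl-5-[(2S)-6-methylhept-5-en-2-yl]-3-oxodec-8-enoate | CC(=O)O[C@@H]([C@@H]([C@@H](CO[Si](C)(C)C(C)(C)C)C(=O)CC(=O)OC(C)(C)C)[C@@H](C)CCC=C(C)C)C/C(C)=C/CO | intermediate
17 | acylketene from 16 (O=C=CH–C(=O)– at C6/C7 in place of the tert-butyl ester terminus, stereocenters as in 16) | CC(=O)O[C@@H]([C@@H]([C@@H](CO[Si](C)(C)C(C)(C)C)C(=O)C=C=O)[C@@H](C)CCC=C(C)C)C/C(C)=C/CO | intermediate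
18 | (5S,6R,7R,9E)-5-{[(TBS)oxy]methyl}-9-methyl-6-[(2S)-6-methylhept-5-en-2-yl]-2,4-dioxo-1-oxacycloundec-9-en-7-yl acetate | CC(=O)O[C@@H]1C/C(C)=C/COC(=O)CC(=O)[C@H](CO[Si](C)(C)C(C)(C)C)[C@H]1[C@@H](C)CCC=C(C)C | intermediate
19 | (1R,3E,8S,9R)-8-{[(TBS)oxy]methyl}-3-methyl-9-[(2S)-6-methylhept-5-en-2-yl]-7-oxocyclonon-3-en-1-yl acetate | CC(=O)O[C@@H]1C/C(C)=C/CCC(=O)[C@H](CO[Si](C)(C)C(C)(C)C)[C@H]1[C@@H](C)CCC=C(C)C | intermediate
20 | potassium enolate of 19 (C6=C7 enolate, oxygen on C7, ring-cis) | CC(=O)O[C@@H]1C/C(C)=C/C/C=C(/[O-])[C@H](CO[Si](C)(C)C(C)(C)C)[C@H]1[C@@H](C)CCC=C(C)C.[K+] | intermediate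
21 | (1R,3E,6E,8S,9R)-8-{[(TBS)oxy]methyl}-3-methyl-9-[(2S)-6-methylhept-5-en-2-yl]-7-{[(trifluoromethyl)sulfonyl]oxy}cyclonona-3,6-dien-1-yl acetate | CC(=O)O[C@@H]1C/C(C)=C/C/C=C(/OS(=O)(=O)C(F)(F)F)[C@H](CO[Si](C)(C)C(C)(C)C)[C@H]1[C@@H](C)CCC=C(C)C | intermediate
22 | (1R,3E,6E,8R,9R)-8-{[(TBS)oxy]methyl}-7-formyl-3-methyl-9-[(2S)-6-methylhept-5-en-2-yl]cyclonona-3,6-dien-1-yl acetate | CC(=O)O[C@@H]1C/C(C)=C/C/C=C(/C=O)[C@H](CO[Si](C)(C)C(C)(C)C)[C@H]1[C@@H](C)CCC=C(C)C | intermediate
23 | (1R,3E,6E,8R,9R)-7-formyl-8-(hydroxymethyl)-3-methyl-9-[(2S)-6-methylhept-5-en-2-yl]cyclonona-3,6-dien-1-yl acetate | CC(=O)O[C@@H]1C/C(C)=C/C/C=C(/C=O)[C@H](CO)[C@H]1[C@@H](C)CCC=C(C)C | intermediate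
24 | (1R,3E,6E,8R,9R)-7,8-diformyl-3-methyl-9-[(2S)-6-methylhept-5-en-2-yl]cyclonona-3,6-dien-1-yl acetate | CC(=O)O[C@@H]1C/C(C)=C/C/C=C(/C=O)[C@H](C=O)[C@H]1[C@@H](C)CCC=C(C)C | target

Total step count: 14. Longest linear sequence: 13 steps (step 1, then steps 3 to 14).

Steps most likely to fail

1. Step 10. The enolate and π-allyl partner may fail to close the strained nine-membered ring. They could instead collapse by proton transfer and β-hydride loss to a ring-opened diene ketone, bond at the substituted terminus C3 to give a seven-membered ring, or suffer base-induced loss of the silyloxy group beside the ketone. The fallback sets out from 16 and replaces the unstabilised enolate by a stabilised carbon nucleophile. Methyl chloroformate and pyridine convert the allylic alcohol into the allylic methyl carbonate F1. Pd(PPh3)4 at high dilution in THF should then cyclise the β-keto ester onto the unsubstituted allyl terminus (Tsuji–Trost allylic alkylation) to the nine-membered β-keto tert-butyl ester F2. Thermolysis of F2 in mesitylene at 160 °C, with loss of 2-methylpropene and CO2, returns to the route at 19.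

2. Step 4. Reagent control may not override the facial preference of the doubly α-branched aldehyde, giving poor discrimination at C1, and the dienol ether may also react at its α-carbon. The fallback sets out from 9 and sets C1 by enamine catalysis. L-proline-catalysed aldol addition of acetone (Re-face attack) should give the β-hydroxy ketone F3, and TESOTf with 2,6-lutidine gives its triethylsilyl ether F4. Horner–Wadsworth–Emmons olefination with triethyl phosphonoacetate and NaH (excess, since the nitro group consumes base) gives the (E)-enoate F5 after removal of the minor olefin isomer. Reduction with i-Bu2AlH at −78 °C gives the allylic alcohol F6 and MnO2 the enal F7. Selective removal of the triethylsilyl group with HF·pyridine returns to the route at 10.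

3. Step 9. Intermolecular capture of the acylketene (oligomers, or return to the tert-butyl ester) may outrun closure of the eleven-membered ring. The fallback sets out from 14 and closes the ring by C–C bond formation. Bromoacetyl bromide and pyridine acylate the allylic alcohol to the bromoacetate F8. SmI2 in THF at high dilution (intramolecular Reformatsky reaction) should close the eleven-membered β-hydroxy lactone F9 as a mixture at the new carbinol. Dess–Martin oxidation returns to the route at 18.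

Further compounds
F1 | step 10 | tert-butyl (4S,5R,6R,8E)-6-acetoxy-4-{[(TBS)oxy]methyl}-10-[(methoxycarbonyl)oxy]-8-methyl-5-[(2S)-6-methylhept-5-en-2-yl]-3-oxodec-8-enoate | CC(=O)O[C@@H]([C@@H]([C@@H](CO[Si](C)(C)C(C)(C)C)C(=O)CC(=O)OC(C)(C)C)[C@@H](C)CCC=C(C)C)C/C(C)=C/COC(=O)OC
F2 | step 10 | tert-butyl (3E,6R,7R,8S)-6-acetoxy-8-{[(TBS)oxy]methyl}-4-methyl-7-[(2S)-6-methylhept-5-en-2-yl]-9-oxocyclonon-3-ene-1-carboxylate (ketone 19 carrying CO2t-Bu at C6, both C6 epimers) | CC(=O)O[C@@H]1C/C(C)=C/CC(C(=O)OC(C)(C)C)C(=O)[C@H](CO[Si](C)(C)C(C)(C)C)[C@H]1[C@@H](C)CCC=C(C)C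
F3 | step 4 | (4R,5R,6R)-6-{[(TBS)oxy]methyl}-4-hydroxy-5-[(2S)-6-methylhept-5-en-2-yl]-7-nitroheptan-2-one | O[C@@H]([C@@H]([C@@H](CO[Si](C)(C)C(C)(C)C)C[N+](=O)[O-])[C@@H](C)CCC=C(C)C)CC(C)=O
F4 | step 4 | (4R,5R,6R)-6-{[(TBS)oxy]methyl}-5-[(2S)-6-methylhept-5-en-2-yl]-7-nitro-4-[(triethylsilyl)oxy]heptan-2-one | CC[Si](CC)(CC)O[C@@H]([C@@H]([C@@H](CO[Si](C)(C)C(C)(C)C)C[N+](=O)[O-])[C@@H](C)CCC=C(C)C)CC(C)=O
F5 | step 4 | ethyl (2E,5R,6R,7R)-7-{[(TBS)oxy]methyl}-3-methyl-6-[(2S)-6-methylhept-5-en-2-yl]-8-nitro-5-[(triethylsilyl)oxy]oct-2-enoate | CC[Si](CC)(CC)O[C@@H]([C@@H]([C@@H](CO[Si](C)(C)C(C)(C)C)C[N+](=O)[O-])[C@@H](C)CCC=C(C)C)C/C(C)=C/C(=O)OCC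
F6 | step 4 | (2E,5R,6R,7R)-7-{[(TBS)oxy]methyl}-3-methyl-6-[(2S)-6-methylhept-5-en-2-yl]-8-nitro-5-[(triethylsilyl)oxy]oct-2-en-1-ol | CC[Si](CC)(CC)O[C@@H]([C@@H]([C@@H](CO[Si](C)(C)C(C)(C)C)C[N+](=O)[O-])[C@@H](C)CCC=C(C)C)C/C(C)=C/CO
F7 | step 4 | (2E,5R,6R,7R)-7-{[(TBS)oxy]methyl}-3-methyl-6-[(2S)-6-methylhept-5-en-2-yl]-8-nitro-5-[(triethylsilyl)oxy]oct-2-enal | CC[Si](CC)(CC)O[C@@H]([C@@H]([C@@H](CO[Si](C)(C)C(C)(C)C)C[N+](=O)[O-])[C@@H](C)CCC=C(C)C)C/C(C)=C/C=O
F8 | step 9 | (2E,5R,6R,7S)-5-acetoxy-7-{[(TBS)oxy]methyl}-3-methyl-6-[(2S)-6-methylhept-5-en-2-yl]-8-oxooct-2-en-1-yl bromoacetate | CC(=O)O[C@@H]([C@@H]([C@@H](CO[Si](C)(C)C(C)(C)C)C=O)[C@@H](C)CCC=C(C)C)C/C(C)=C/COC(=O)CBr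
F9 | step 9 | (5S,6R,7R,9E)-5-{[(TBS)oxy]methyl}-4-hydroxy-9-methyl-6-[(2S)-6-methylhept-5-en-2-yl]-2-oxo-1-oxacycloundec-9-en-7-yl acetate (both C4 epimers) | CC(=O)O[C@@H]1C/C(C)=C/COC(=O)CC(O)[C@H](CO[Si](C)(C)C(C)(C)C)[C@H]1[C@@H](C)CCC=C(C)C
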